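A small charge of impurity, 8.9 mM, sits in the flask beside 7 mol% of free catalyst, less than the catalyst charged, so we treat it as a correction. We suppose that one impurity removes one free catalyst, which leaves two amounts to compare: impurity charged and catalyst charged.

all flasks: impurity 8.9 mM
- grey: substrate 0.80 M; free catalyst 9.8 mol%; run made earlier
- red: substrate 0.80 M; free catalyst 15 mol%; run made earlier
- ochre: substrate 1.2 M; free catalyst 7 mol%; run made earlier
- flask: substrate 0.80 M; free catalyst 7 mol%; time 50 min

| run | time / min | isomer of the product / % | target / % |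
|---|---|---|---|
| grey | 4.00 | 44.2 | 50.9 |
| grey | 8.00 | 47.4 | 51.2 |
| grey | 15.0 | 48.2 | 52.0 |
| grey | 25.0 | 48.5 | 51.4 |
| grey | 50.0 | 48.7 | 51.8 |
| red | 10.0 | 38.3 | 62.4 |
| red | 20.0 | 38.3 | 61.2 |
| red | 30.0 | 38.3 | 62.1 |
| red | 40.0 | 37.8 | 62.0 |
| red | 50.0 | 39.0 | 61.8 |
| ochre | 4.00 | 42.3 | 48.7 |
| ochre | 8.00 | 48.8 | 49.4 |
| ochre | 15.0 | 50.4 | 48.4 |
| ochre | 25.0 | 50.8 | 49.1 |
| ochre | 50.0 | 50.4 | 49.9 |

(each reading ± 0.5 percentage points)

- a reading or a percentage of target counts all its forms, free or not

1. ratio of isomer of the product to target at 1.0 s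
2. ratio of isomer of the product to target at 50 min
3. which of isomer of the product and target there is more of at 50 min

In the flask, impurity charged over catalyst charged is 15.9%, the lost share. At 0.80 M of substrate, the end ratio of isomer to target falls from 0.940 in the grey run to 0.631 in the red run as the catalyst rises. We therefore let it go inversely with the unspent catalyst, the loading times one minus the lost share. Grey has a lost share of 11.4%. Scaling from grey by loading gives 1.32, and the correction lifts this to 1.39, with isomer ahead. The earliest readings, in the grey and ochre runs, stand at 4.00 min, so we commit to no figure for 1.0 s.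

The forecast gives 0.9 at 1.0 s, and 1.25 at 50 min with isomer of the product ahead, a lower end ratio than ours. It holds that “The initial ratio must be lower than the final one.”

The flask gives 0.0435 at 1.0 s, far below the forecast. At 50 min it gives 1.28, above the forecast and below ours, with isomer of the product ahead.

    free catalyst + other conformer → free catalyst + isomer of the product (k = 2.10 M⁻¹ s⁻¹)
    substrate ⇌ other conformer (K = 13.0, k = 0.120 s⁻¹)
    free catalyst + target ⇌ idle complex (K = 42.0 M⁻¹, k = 0.770 M⁻¹ s⁻¹)
    substrate ⇌ dormant form (K = 0.670, k = 0.0340 s⁻¹)
    substrate + free catalyst → free catalyst + target (k = 2.90 M⁻¹ s⁻¹)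
    free catalyst + impurity → spent catalyst (k = 2500 M⁻¹ s⁻¹)

At 50.0 min, spent catalyst in the flask stands at 15.9% of the catalyst charged, beside our lost share of 15.9%, while 78.1% is idle complex and 6.05% is free. The neighbouring flask holds 0.022 M of impurity, which makes the lost share 39.3%. Scaling the flask's ratio by the two unspent parts gives 1.77. That neighbour shows 39.3% spent catalyst and an end ratio of 1.63.

The runs were computed for substances that don't exist, noise included.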